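Monday's run, with 0.30 equiv of partner on 0.24 M of substrate, holds 22.3% product at 25.0 min, less than the 30% conversion I want to look at, so I charge the next flask with 0.600 equiv of partner and keep the loading at 0.5 mol%.

in all of them: free catalyst 0.5 mol%

| charge | substrate | partner | remark |
|---|---|---|---|
| Sunday's | 0.16 M | 0.60 equiv | run made earlier |
| Wednesday's | 0.36 M | 0.60 equiv | run made earlier |
| Monday's | 0.24 M | 0.30 equiv | run made earlier |
| flask | 0.24 M | 0.600 equiv |  |

- Sunday's (time / min: product / %, substrate / %): 1.33: 2.7, 95.8; 4.00: 8.4, 90.8; 6.00: 12.0, 87.8; 10.0: 19.1, 81.3; 15.0: 24.3, 75.2; 20.0: 28.9, 71.2; 25.0: 31.5, 69.1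
- Wednesday's (time / min: product / %, substrate / %): 2.00: 9.6, 89.7; 3.00: 14.4, 86.9; 4.00: 18.1, 82.7; 6.00: 24.6, 75.2; 10.0: 35.6, 64.6; 15.0: 40.9, 58.6; 25.0: 42.1, 57.5
- Monday's (time / min: product / %, substrate / %): 2.00: 5.6, 94.3; 6.00: 12.6, 86.9; 12.0: 19.8, 79.7; 15.0: 20.6, 79.5; 25.0: 22.3, 78.9

(each reading ± 0.5 percentage points)

- apparent order in free catalyst when 30% of the substrate are converted (percent change of the rate of making product for one percent more free catalyst charged)

- the earlier runs were read with a standard deviation of 0.5 percentage points
- steps under discussion: partner + free catalyst <-> catalyst intermediate A; substrate + catalyst intermediate A -> catalyst intermediate B; catalyst intermediate B -> free catalyst + product; partner -> decomposed reagent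

The question is how far 30% lies below the level at which this flask stops making product. Sunday's and Wednesday's runs share equivalents and loading. Their concentrations differ by a factor 2.25, and their early product rates, in percent per minute, read to 2.00 min in Wednesday's run and to 4.00 min in Sunday's, by 2.29. So I freeze one thing: I assume that on the percent scale, at fixed equivalents and loading, more concentration acts like more catalyst, while the first-order decomposition of partner keeps its own clock.

Their last readings then give 0.358, the percent change of the stopping product for one percent more catalyst, my stop slope. It is a reading, and Sunday's product is still rising at 25.0 min.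

Carried to 0.24 M, the slope puts this flask's stop near 36.4%, a gap of 6.4 percentage points above the look point. Near the stop, I take the rate to follow that gap, so one percent on the stop is stretched by stop over gap. My order is 2.03.

The forecast says 1.6, on the ground that “More catalyst reaches 30% sooner, so less partner has decayed”. I hold to the higher figure, and with that gap I bracket the loading narrowly.

The flask gives 1.9.

    partner + free catalyst ⇌ catalyst intermediate A (K = 613 M⁻¹, k = 248 M⁻¹ min⁻¹)
    substrate + catalyst intermediate A → catalyst intermediate B (k = 39.1 M⁻¹ min⁻¹)
    catalyst intermediate B → free catalyst + product (k = 169 min⁻¹)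
    partner → decomposed reagent (k = 0.0570 min⁻¹)

The flask reaches 30% at 12.1 min, and at 30.0 min it holds 37.4% product with 0.0774% of the partner charge left. With that product as the stop, the stop slope gives 1.81. Wednesday's run passes 30% between 6.00 min and 10.0 min, and on its last reading of 42.1% the same slope gives 1.25.

The numbers in the tables are simulated on assumed constants, noise included.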